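You asked for a quick figure for the late end of these runs, the target standing at 2.0 min, and your hunch was that the protic impurity barely shows there. The flasks and the question first.

common to all: starting material 0.20 M; time 2.0 min

| charge | protic impurity |
|---|---|
| violet | 2.00 mM |
| ochre | 2.50 mM |
| green | 4.00 mM |

    intermediate B ⇌ intermediate C (K1 = 2.9, k1 = 0.074 /s)
    starting material + protic impurity → quenched substrate (k2 = 110 /M/s)
    starting material ⇌ intermediate A (K3 = 0.74, k3 = 0.10 /s)
    starting material + intermediate C → side product (k4 = 0.82 /M/s)
    intermediate A → intermediate B (k5 = 0.038 /s)
    intermediate A → intermediate C (k6 = 0.075 /s)
    starting material → target (k7 = 0.015 /s)

1. amount of target at the end, in percent of the starting material charged for violet, ochre, green, in this order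
2. the shape of the row from first to last (falls, then rises / rises, then falls / hardly changes / falls all the way / rises all the way)

- percent here means starting material units held: one side product counts as two
- "hardly changes" means that all values lie within two and a half points (for a concentration: within two and a half percent of the largest)
- run time (violet): 2.0 min

We work in powers of ten. With c(starting material) so large, the quench is pseudo-first-order in the protic impurity, and its rate stands far above the forward rate constant from starting material to intermediate A:

log10(k2·c(starting material) / k3) = 2.34

So c(protic impurity) halves in 0.0315 s, much sooner than the 0.12 min that starting material needs in violet by step 3 alone, forward rate only. The impurity is thus the limiting reagent of the quench and removes one starting material each. That gives the quantity we carry, the impurity share, meaning the charge of protic impurity over the charge of starting material: 1.00% in violet and 2.00% in green, or in decades: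

−2.00 and −1.70

For the level, we set the side product aside. Starting material goes to target by step 7 or onward through intermediate A, which returns at k3/K3 and leaves at k5 + k6:

k7 / (k7 + k3·(k5 + k6)/(k5 + k6 + k3/K3)) = 24.8%

Our row therefore stands somewhat below 24.8%, by an amount we do not reckon by hand. If target follows the charge left after the quench, it falls from violet to green by about

(2.00% − 1.00%) × 24.8% = 0.25 percentage points

so we commit to a row that hardly changes.

Your forecast gives 20.4%, 20.3% and 20.2%, shape "hardly changes", on the grounds that the “impurity is quenched within about a second”. Its level stands below our 24.8%.

The flask gives 19.1%, 19.0% and 18.9%: hardly changes.

Taken with the flask's own target, the share predicts a fall across the row of (2.00% − 1.00%) × 19.1% = 0.19 points, and the row shows 0.2 points. At 2.00 min green holds 2.00% of quenched substrate, which is its share, with 0% of its protic impurity left. The level of the row is another matter, and part of what holds it down is the reaction of intermediate A to intermediate C: with that step taken out of green, target stands at 31.0% instead of 18.9%. Ochre, with a share of 1.25%, holds 1.25% of quenched substrate.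

The constants used here were set for the occasion; the result is computed.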